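**Strategy.** The route rests on one disconnection: C2 and C7, the two oxygenated carbons that stand 1,6 to each other on both arcs of the ten-membered ring, are joined back to a C2=C7 olefin. That olefin is the bond shared by rings B and C of a hydrophenanthrene whose ring C is a Birch-reduced anisole (methoxy carbon = C5). Ozonolysis cuts it and delivers the ten-membered C2/C7 diketone in one operation, with no C–C bond to be made in a medium ring. The precursor 36 is a rigid tricycle that already holds C1, C8–C12, the ring A epoxide and the C17–C19 unit, tied to O9 as a γ-lactone.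

Key step: step 23

Conventions: atoms carry the numbers of the target (C1 quaternary ring-fusion carbon, C2–C10 round the ten-membered ring, C11–C14 ring A, C15/C20 methyls, C16 methylene, C17–C19 lactone unit); β is the face of the C1 methyl; ring A = C1, C10–C14, ring B = C1, C2, C7–C10, ring C = C2–C7.
Assumption: the imine of 4 with (R)-1-phenylethanamine adds to the enone with the facial sense known for imines of 2-substituted cyclic ketones, which corresponds to the (R) quaternary centre drawn; if the sense were opposite, the (S)-amine would be used.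

**Route**

Step 1
Reactants: 1 6-methoxy-3,4-dihydronaphthalen-2(1H)-one
Product: 4 (±)-6-methoxy-1-methyl-3,4-dihydronaphthalen-2(1H)-one, via pyrrolidine enamine 2 (not isolated), via iminium iodide 3 (not isolated)
Conditions: pyrrolidine, PhH, reflux (−H2O); MeI, MeCN, reflux; aq. AcOH
Reagents that add atoms: iodomethane CI; water O
Why: Stork enamine alkylation, in which the arene-conjugated enamine is C-methylated only at the benzylic C1 and hydrolysis returns the ketone; the new centre is racemic and is resolved dynamically in step 2.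

Step 2
Reactants: 4 (±)-6-methoxy-1-methyl-3,4-dihydronaphthalen-2(1H)-one; 5 (R)-1-phenylethanamine; 6 pent-1-en-3-one
Product: 9 (R)-6-methoxy-1-methyl-1-(3-oxopentyl)-3,4-dihydronaphthalen-2(1H)-one, via ketimine 7 (not isolated), via Michael adduct imine 8 (not isolated)
Conditions: 5, TsOH (cat.), PhMe, reflux (−H2O); 6, THF, rt; 10% aq. AcOH
Reagents that add atoms: water O
Why: Asymmetric Michael addition of a chiral imine through its more substituted secondary enamine tautomer, in which the enone is taken up on the enamine face anti to the phenyl group of the auxiliary, so that both enantiomers of 4 converge on the (R) quaternary C1 and hydrolysis releases the amine.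

Step 3
Reactants: 9 (R)-6-methoxy-1-methyl-1-(3-oxopentyl)-3,4-dihydronaphthalen-2(1H)-one
Product: 10 (S)-7-methoxy-1,4a-dimethyl-4,4a,9,10-tetrahydrophenanthren-2(3H)-one (C12 ketone; C10=C11; C1 methyl β)
Conditions: NaOMe, MeOH, 60 °C
Reagents that add atoms: none
Why: Intramolecular aldol condensation (second half of a Robinson annulation) of the ethyl ketone onto the ring ketone closes ring A as the C10=C11 enone without touching C1.

Step 4
Reactants: 10 tricyclic enone
Product: 11 C12 ethyl dienol ether (C9=C10 and C11=C12)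
Conditions: HC(OEt)3, TsOH (cat.), EtOH/dioxane, rt
Reagents that add atoms: triethyl orthoformate CCOC(OCC)OCC
Why: Acid-catalysed formation of the extended dienol ether of a 2-methylcyclohexenone, as practised on steroidal 4-en-3-ones, shifts unsaturation to C9=C10 and makes C9 nucleophilic.

Step 5
Reactants: 11 C12 ethyl dienol ether
Product: 12 9β-hydroxy C10=C11 enone
Conditions: mCPBA, THF/H2O (pH 7 buffer), 0 °C
Reagents that add atoms: 3-chloroperbenzoic acid OOC(=O)c1cccc(Cl)c1; water O
Why: Vinylogous (γ) hydroxylation of a dienol ether by peracid, in which oxygen adds axially at C9 (β, the 6β-type outcome of steroid dienol ethers) and hydrolysis of the oxocarbenium ion returns the enone; the C9 configuration is uncritical because it is reset in step 17.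

Step 6
Reactants: 12 9β-hydroxy enone
Product: 14 9β-trimethylsilyloxy C11=C12 trimethylsilyl enol ether (H-10 α), via dilithium enolate alkoxide 13 (not isolated)
Conditions: Li (2.2 equiv), NH3(l)/THF, −78 °C; isoprene; NH3 off; TMSCl, Et3N, THF, −78 → 0 °C
Reagents that add atoms: chlorotrimethylsilane C[Si](C)(C)Cl
Why: Dissolving-metal conjugate reduction with enolate trapping, in which the C9 hydroxyl is the single proton donor (and as alkoxide is no leaving group), axial protonation at C10 gives the trans ring fusion (H-10 α, anti to the C1 methyl) and the regiodefined C11=C12 enolate is silylated.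

Step 7
Reactants: 14 bis-silyl enol ether
Product: 16 9β,11α-bis(trimethylsilyloxy) C12 ketone, via silyloxy epoxide 15 (not isolated)
Conditions: DMDO, acetone/CH2Cl2, −78 → 0 °C
Reagents that add atoms: dimethyldioxirane CC1(C)OO1
Why: Rubottom oxidation, in which the enol ether is epoxidised from the α face, away from the axial C1 methyl that stands 1,3 to C11, and 1,4-silyl migration gives the tertiary silyloxy ketone with O11 α and the C11 methyl β.

Step 8
Reactants: 16 bis-silyloxy C12 ketone
Product: 18 C12=C13 enol triflate, via potassium enolate 17 (not isolated)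
Conditions: KN(SiMe3)2, THF, −78 °C; PhNTf2
Reagents that add atoms: N-phenylbis(trifluoromethanesulfonimide) O=S(=O)(N(c1ccccc1)S(=O)(=O)C(F)(F)F)C(F)(F)F
Why: Enolate O-triflation, regiodefined because the C12 ketone can enolise only towards C13 (C11 is quaternary); no stereocentre is formed.

Step 9
Reactants: 18 enol triflate
Product: 20 9β,11α-diol with C12=C13 olefin, via bis-silyl ether 19 (not isolated)
Conditions: Pd(OAc)2 (cat.), PPh3, Bu3N, HCO2H, DMF, 60 °C; then K2CO3, MeOH, rt
Reagents that add atoms: none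
Why: Palladium-catalysed formate reduction of a vinyl triflate (oxidative addition, hydride transfer from formate, reductive elimination) gives the olefin, and methanolysis removes both TMS ethers; no stereocentre changes.

Step 10
Reactants: 20 allylic diol
Product: 21 12α,13α-epoxy-9β,11α-diol
Conditions: mCPBA, NaHCO3, CH2Cl2, 0 °C
Reagents that add atoms: 3-chloroperbenzoic acid OOC(=O)c1cccc(Cl)c1
Why: Hydroxyl-directed peracid epoxidation of a cyclic allylic alcohol, in which the α C11 hydroxyl guides the reagent to the α face, which is also the face free of the C1 and C11 methyls.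

Step 11
Reactants: 21 epoxy diol
Product: 22 9β,11α,12α-triol with C13=C14 olefin
Conditions: LiNEt2 (from Et2NH, n-BuLi; 5 equiv), Et2O/THF, 0 °C → rt; aq. NH4Cl
Reagents that add atoms: none
Why: Base-induced isomerisation of an epoxide to an allylic alcohol by syn β-elimination, in which only C14 offers a β-hydrogen (C11 is quaternary), so the C13–O bond breaks, oxygen stays on C12 with its α configuration and the olefin appears at C13=C14.

Step 12
Reactants: 22 allylic triol
Product: 23 Birch diene (C4=C5 methyl enol ether; C2=C7 ring-fusion olefin)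
Conditions: Li, NH3(l)/THF, t-BuOH, −78 → −33 °C; MeOH, NH4Cl
Reagents that add atoms: none
Why: Birch reduction of a 3,4-dialkylanisole, in which protonation ortho and meta to the methoxy group leaves the enol ether and the tetrasubstituted C2=C7 olefin; the hydroxyls react as lithium alkoxides (none is benzylic) and the isolated C13=C14 olefin is inert.

Step 13
Reactants: 23 Birch diene
Product: 24 C5 dioxolane 9β,11α,12α-triol
Conditions: ethylene glycol, PPTS (cat.), CH2Cl2, rt
Reagents that add atoms: ethylene glycol OCCO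
Why: Acid-catalysed acetal exchange, in which protonation of the enol ether at C4 and capture by the diol give the ketal without a free ketone, so the C2=C7 olefin does not move into conjugation.

Step 14
Reactants: 24 dioxolane triol
Product: 25 11,12-cyclic methyl orthobutanoate (orthoester carbon a mixture)
Conditions: PrC(OMe)3, PPTS (cat.), CH2Cl2, rt
Reagents that add atoms: trimethyl orthobutanoate CCCC(OC)(OC)OC
Why: Cyclic orthoester formation, possible only for the cis C11/C12 diol, masks both hydroxyls for steps 15–18 and already carries the butanoyl chain destined for O12, while the C9 hydroxyl stays free.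

Step 15
Reactants: 25 orthoester
Product: 26 C9 ketone
Conditions: DMP, pyridine, CH2Cl2, 0 °C
Reagents that add atoms: none
Why: Dess–Martin oxidation of the only free secondary alcohol under buffered conditions that spare orthoester, ketal and the C2=C7 olefin.

Step 16
Reactants: 26 C9 ketone
Product: 28 8-hydroxy C9 ketone (C8 epimers), via potassium dienolate 27 (not isolated)
Conditions: KN(SiMe3)2, THF, −78 °C; 3-phenyl-2-(phenylsulfonyl)oxaziridine
Reagents that add atoms: 3-phenyl-2-(phenylsulfonyl)oxaziridine O=S(=O)(c1ccccc1)N1OC1c1ccccc1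
Why: Enolate hydroxylation with a sulfonyloxaziridine, in which deprotonation occurs at C8 (α to the ketone and allylic) and the dienolate reacts at its α carbon; the C8 configuration is irrelevant because C8 becomes a ketone in step 18.

Step 17
Reactants: 28 8-hydroxy C9 ketone
Product: 29 8,9β-diol
Conditions: NaBH4, MeOH, −20 °C
Reagents that add atoms: none
Why: Borohydride reduction, in which hydride reaches C9 from the α face, away from the axial C1 methyl that stands 1,3 on ring B, and gives the axial 9β-alcohol.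

Step 18
Reactants: 29 8,9β-diol
Product: 30 9β-hydroxy C8 enone
Conditions: MnO2, CH2Cl2, rt
Reagents that add atoms: none
Why: Chemoselective MnO2 oxidation of the allylic C8 alcohol (the saturated C9 carbinol is untouched) gives the tetrasubstituted enone, which also deactivates C2=C7 towards the oxidant of step 20.

Step 19
Reactants: 30 orthoester enone
Product: 31 12α-butanoate 9β,11α-diol C8 enone
Conditions: PPTS (cat.), THF/H2O, rt
Reagents that add atoms: water O
Why: Mild hydrolysis of the cyclic orthoester through its dioxolanylium ion, which opens to the ester on the secondary, axial C12 oxygen and frees the tertiary C11 hydroxyl while the C5 dioxolane survives.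

Step 20
Reactants: 31 allylic butanoate
Product: 32 13α,14α-epoxide
Conditions: VO(acac)2 (cat.), t-BuOOH, CH2Cl2, rt
Reagents that add atoms: tert-butyl hydroperoxide CC(C)(C)OO
Why: Hydroxyl-directed vanadium-catalysed epoxidation, in which the homoallylic α C11 hydroxyl delivers oxygen to the α face of C13=C14, the β face being shielded by the neighbouring C1 methyl, and the enone olefin is too electron-poor to react.

Step 21
Reactants: 32 epoxy hydroxy enone; 33 2-bromopropanoyl bromide
Product: 34 9β-(2-bromopropanoate) (CHBr carbon a mixture)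
Conditions: pyridine, CH2Cl2, −20 °C
Reagents that add atoms: none
Why: O-Acylation of the secondary C9 hydroxyl by an acid bromide (the tertiary C11 hydroxyl does not react) places the C17–C19 unit as a tether on the β face; the CHBr centre becomes an enolate in step 22.

Step 22
Reactants: 34 bromopropanoate
Product: 36 tricyclic ring-fusion olefin with O9 γ-lactone and 8α-hydroxyl (key-step precursor), via samarium enolate 35 (not isolated)
Conditions: SmI2 (2.5 equiv), THF, −78 °C; aq. NH4Cl
Reagents that add atoms: none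
Why: Intramolecular Reformatsky reaction, in which the trivalent samarium ester enolate held on the β oxygen at C9 can reach the C8 carbonyl only from the β face, so C17 is bonded β and the C8 hydroxyl is α (cis-fused γ-lactone); the C17 methyl should take the convex side and is corrected in step 25.

Step 23
Reactants: 36 tricyclic ring-fusion olefin
Product: 39 ten-membered C2/C7 diketone, via primary ozonide 37 (not isolated), via bridged 1,2,4-trioxolane 38 (not isolated)
Conditions: O3, CH2Cl2, −78 °C (Sudan red 7B end-point); Me2S, −78 → 0 °C; neutral work-up, used at once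
Reagents that add atoms: ozone [O-][O+]=O
Why: Ozone adds to the electron-rich tetrasubstituted C2=C7 olefin by 1,3-dipolar cycloaddition to give 37, which cycloreverts and recloses within the molecule to trioxolane 38; dimethyl sulfide then reduces the peroxide to the C2 and C7 ketones, the closest precedent being ozonolysis of ring-fusion olefins of octalin type to cyclodecane-1,6-diones. No ring is closed by bond formation: the ten-membered ring C1–C10 appears because the bond common to six-membered rings B and C is cut, and no stereocentre is created. The step needs only chemoselectivity, which is secured because C2=C7 is the single C=C bond of 36 and epoxide, esters, lactone, ketal and tertiary alcohols are inert to ozone at −78 °C. Aprotic medium, titration to the indicator end-point and immediate reduction guard against over-oxidation next to the free C8 hydroxyl. Neutral work-up and direct use are required because C3 and C6, the only enolisable positions, could each attack the opposite ketone across the ring.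

Step 24
Reactants: 39 ten-membered diketone
Product: 40 7-hydroxy C2 ketone (O9 lactone)
Conditions: Me4NBH(OAc)3, MeCN/AcOH, −30 °C
Reagents that add atoms: none
Why: Hydroxyl-directed triacetoxyborohydride reduction (Evans–Saksena type), in which hydride is delivered internally from the borate of the C8 hydroxyl while the ring keeps C6 and C9 anti about C7–C8, placing the new hydroxyl anti to O8 as in the target; the C2 ketone, next to quaternary C1 and with no hydroxyl in reach, is not reduced.

Step 25
Reactants: 40 7-hydroxy O9 lactone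
Product: 42 9-hydroxy O7 lactone with natural C17, via 17-epi O7 lactone 41 (not isolated)
Conditions: DBU, PhMe, 40 °C
Reagents that add atoms: none
Why: Base-mediated acyl shift and epimerisation, in which the C7 hydroxyl takes over the lactone carbonyl because a γ-lactone trans-fused across C7–C8 suits the ten-membered ring better than one cis-fused across C8–C9, and reversible enolisation then places the C17 methyl cis to the small C8 hydroxyl and trans to C9.

Step 26
Reactants: 42 9-hydroxy O7 lactone
Product: 43 9-acetate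
Conditions: Ac2O, pyridine, DMAP (cat.), CH2Cl2, 0 °C
Reagents that add atoms: acetic anhydride CC(=O)OC(C)=O
Why: Acylation of the only secondary hydroxyl (C9); the tertiary C8 and C11 hydroxyls do not react under these conditions.

Step 27
Reactants: 43 9-acetate C2 ketone
Product: 45 (Z)-C3=C4 enone as 8,11-bis(trimethylsilyl) ether, via tris-silyl enol ether 44 (not isolated)
Conditions: TMSOTf, Et3N, CH2Cl2, −78 → 0 °C; then Pd(OAc)2, MeCN, rt
Reagents that add atoms: trimethylsilyl triflate C[Si](C)(C)OS(=O)(=O)C(F)(F)F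
Why: Saegusa–Ito oxidation, in which the C2 ketone can enolise only towards C3 (C1 is quaternary), the divalent palladium enolate undergoes β-hydride elimination to C3=C4, and the cis olefin is the less strained geometry in a ten-membered ring; the two tertiary hydroxyls are silylated in the same operation.

Step 28
Reactants: 45 (Z)-enone
Product: 46 C2 allylic alcohol
Conditions: NaBH4, CeCl3·7H2O, MeOH, −78 °C
Reagents that add atoms: none
Why: Luche 1,2-reduction under Felkin–Anh control by quaternary C1, in which hydride enters C2 from the side of the C1 methyl, anti to the bulkier C14 branch, so that O2 ends anti to the methyl as in the target.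

Step 29
Reactants: 46 C2 allylic alcohol
Product: 47 2,12-dibutanoate
Conditions: (PrCO)2O, DMAP, pyridine, CH2Cl2, rt
Reagents that add atoms: butanoic anhydride CCCC(=O)OC(=O)CCC
Why: Acylation of the one free (secondary, allylic) hydroxyl; the tertiary alcohols are silyl-protected.

Step 30
Reactants: 47 dibutanoate ketal
Product: 48 C5 enone 8,11-diol
Conditions: PPTS, acetone/H2O, 40 °C
Reagents that add atoms: water O
Why: Acid hydrolysis of the allylic, hence labile, dioxolane to the C5 enone and of both TMS ethers; the epoxide, flanked by an acyloxy group and a quaternary carbon, is slow to open.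

Step 31
Reactants: 48 C5 enone
Product: 50 6-chloro C5 enone as 8,11-bis(trimethylsilyl) ether, via silyl dienol ether 49 (not isolated)
Conditions: TMSOTf, Et3N, CH2Cl2, −78 °C; then NCS, THF, −78 → −20 °C
Reagents that add atoms: trimethylsilyl triflate C[Si](C)(C)OS(=O)(=O)C(F)(F)F; N-chlorosuccinimide O=C1CCC(=O)N1Cl
Why: α-Chlorination through a silyl enol ether, in which soft enolisation of the enone can occur only at C6 (no free enolate, so the C7 acyloxy group is not expelled) and chlorine should add anti to the C7–C8 bond with the C7–O bond in the enol ether plane, i.e. anti to O7 as required; the renewed silylation of the tertiary hydroxyls protects them in step 32.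

Step 32
Reactants: 50 6-chloro enone
Product: 52 CNP0188106.1 (target), via bis-silyl ether 51 (not isolated)
Conditions: Cp2Ti(μ-Cl)(μ-CH2)AlMe2, pyridine (cat.), THF/PhMe, −40 → 0 °C; filtration; then HF·pyridine, THF, 0 °C
Reagents that add atoms: Tebbe reagent C[Al](C)C[Ti](Cl)(C1C=CC=C1)C1C=CC=C1
Why: Tebbe methylenation, in which the titanium methylidene adds to the ketone in preference to the four ester carbonyls at low temperature and is non-basic, so the α-chloro and β-acyloxy groups are neither epimerised nor eliminated; fluoride then removes the two TMS ethers.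

**Compound list**

1 | 6-methoxy-3,4-dihydronaphthalen-2(1H)-one | COc1ccc2c(c1)CCC(=O)C2 | starting material
2 | 1-(6-methoxy-3,4-dihydronaphthalen-2-yl)pyrrolidine | COc1ccc2C=C(N3CCCC3)CCc2c1 | intermediate
3 | C1-methylated pyrrolidinium iminium iodide | COc1ccc2C(C)C(=[N+]3CCCC3)CCc2c1.[I-] | intermediate
4 | (±)-6-methoxy-1-methyl-3,4-dihydronaphthalen-2(1H)-one | COc1ccc2C(C)C(=O)CCc2c1 | intermediate
5 | (R)-1-phenylethanamine | C[C@@H](N)c1ccccc1 | starting material
6 | pent-1-en-3-one | C=CC(=O)CC | starting material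
7 | ketimine of 4 with 5 (C1 epimers equilibrate through the enamine) | COc1ccc2C(C)C(=N[C@H](C)c3ccccc3)CCc2c1 | intermediate
8 | Michael adduct imine with (R) quaternary C1 | COc1ccc2c(c1)CCC(=N[C@H](C)c1ccccc1)[C@]2(C)CCC(=O)CC | intermediate
9 | (R)-6-methoxy-1-methyl-1-(3-oxopentyl)-3,4-dihydronaphthalen-2(1H)-one | COc1ccc2c(c1)CCC(=O)[C@]2(C)CCC(=O)CC | intermediate
10 | (S)-7-methoxy-1,4a-dimethyl-4,4a,9,10-tetrahydrophenanthren-2(3H)-one (C12 ketone; C10=C11; C1 methyl β) | COc1ccc2c(c1)CCC1=C(C)C(=O)CC[C@@]12C | intermediate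
11 | C12 ethyl dienol ether of 10 (C9=C10; C11=C12) | COc1ccc2c(c1)CC=C1C(C)=C(OCC)CC[C@@]12C | intermediate
12 | 9β-hydroxy derivative of enone 10 | COc1ccc2c(c1)C[C@@H](O)C1=C(C)C(=O)CC[C@@]12C | intermediate
13 | dilithium C11=C12 enolate C9 alkoxide (H-10 α) | COc1ccc2c(c1)C[C@@H]([O-])[C@H]1C(C)=C([O-])CC[C@@]12C.[Li+].[Li+] | intermediate
14 | 9β-trimethylsilyloxy C11=C12 trimethylsilyl enol ether (trans ring fusion) | COc1ccc2c(c1)C[C@@H](O[Si](C)(C)C)[C@H]1C(C)=C(O[Si](C)(C)C)CC[C@@]12C | intermediate
15 | 11α,12α-epoxide of 14 | COc1ccc2c(c1)C[C@@H](O[Si](C)(C)C)[C@H]1[C@]3(C)O[C@]3(O[Si](C)(C)C)CC[C@@]12C | intermediate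
16 | 9β,11α-bis(trimethylsilyloxy) C12 ketone (C11 methyl β) | COc1ccc2c(c1)C[C@@H](O[Si](C)(C)C)[C@H]1[C@](C)(O[Si](C)(C)C)C(=O)CC[C@@]12C | intermediate
17 | potassium C12=C13 enolate of 16 | COc1ccc2c(c1)C[C@@H](O[Si](C)(C)C)[C@H]1[C@](C)(O[Si](C)(C)C)C([O-])=CC[C@@]12C.[K+] | intermediate
18 | C12=C13 enol triflate | COc1ccc2c(c1)C[C@@H](O[Si](C)(C)C)[C@H]1[C@](C)(O[Si](C)(C)C)C(OS(=O)(=O)C(F)(F)F)=CC[C@@]12C | intermediate
19 | bis(trimethylsilyl) ether of 20 | COc1ccc2c(c1)C[C@@H](O[Si](C)(C)C)[C@H]1[C@](C)(O[Si](C)(C)C)C=CC[C@@]12C | intermediate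
20 | 9β,11α-diol with C12=C13 olefin | COc1ccc2c(c1)C[C@@H](O)[C@H]1[C@](C)(O)C=CC[C@@]12C | intermediate
21 | 12α,13α-epoxy-9β,11α-diol | COc1ccc2c(c1)C[C@@H](O)[C@H]1[C@](C)(O)[C@@H]3O[C@@H]3C[C@@]12C | intermediate
22 | 9β,11α,12α-triol with C13=C14 olefin | COc1ccc2c(c1)C[C@@H](O)[C@H]1[C@](C)(O)[C@H](O)C=C[C@@]12C | intermediate
23 | Birch diene (C4=C5 methyl enol ether; C2=C7 olefin) | COC1=CCC2=C(C1)C[C@@H](O)[C@H]1[C@](C)(O)[C@H](O)C=C[C@@]12C | intermediate
24 | C5 dioxolane 9β,11α,12α-triol | C1CC2(OCCO2)CC3=C1[C@@]4(C)C=C[C@@H](O)[C@@](C)(O)[C@@H]4[C@H](O)C3 | intermediate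
25 | 11,12-cyclic methyl orthobutanoate (orthoester carbon a mixture) | C1CC2(OCCO2)CC3=C1[C@@]4(C)C=C[C@H]5OC(CCC)(OC)O[C@@]5(C)[C@@H]4[C@H](O)C3 | intermediate
26 | C9 ketone (β,γ-unsaturated) | C1CC2(OCCO2)CC3=C1[C@@]4(C)C=C[C@H]5OC(CCC)(OC)O[C@@]5(C)[C@@H]4C(=O)C3 | intermediate
27 | potassium C8=C9 dienolate | C1CC2(OCCO2)CC3=C1[C@@]4(C)C=C[C@H]5OC(CCC)(OC)O[C@@]5(C)[C@@H]4C([O-])=C3.[K+] | intermediate
28 | 8-hydroxy C9 ketone (C8 epimers) | C1CC2(OCCO2)CC3=C1[C@@]4(C)C=C[C@H]5OC(CCC)(OC)O[C@@]5(C)[C@@H]4C(=O)C3O | intermediate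
29 | 8,9β-diol (C8 epimers) | C1CC2(OCCO2)CC3=C1[C@@]4(C)C=C[C@H]5OC(CCC)(OC)O[C@@]5(C)[C@@H]4[C@H](O)C3O | intermediate
30 | 9β-hydroxy C8 enone (orthoester intact) | C1CC2(OCCO2)CC3=C1[C@@]4(C)C=C[C@H]5OC(CCC)(OC)O[C@@]5(C)[C@@H]4[C@H](O)C3=O | intermediate
31 | 12α-butanoate 9β,11α-diol C8 enone | C1CC2(OCCO2)CC3=C1[C@@]4(C)C=C[C@@H](OC(=O)CCC)[C@@](C)(O)[C@@H]4[C@H](O)C3=O | intermediate
32 | 13α,14α-epoxide of 31 | C1CC2(OCCO2)CC3=C1[C@@]4(C)[C@H]5O[C@H]5[C@@H](OC(=O)CCC)[C@@](C)(O)[C@@H]4[C@H](O)C3=O | intermediate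
33 | 2-bromopropanoyl bromide (racemic) | CC(Br)C(Br)=O | starting material
34 | 9β-(2-bromopropanoate) of 32 (CHBr a mixture) | C1CC2(OCCO2)CC3=C1[C@@]4(C)[C@H]5O[C@H]5[C@@H](OC(=O)CCC)[C@@](C)(O)[C@@H]4[C@H](OC(=O)C(C)Br)C3=O | intermediate
35 | samarium ester enolate (SmI2 on oxygen) | C1CC2(OCCO2)CC3=C1[C@@]4(C)[C@H]5O[C@H]5[C@@H](OC(=O)CCC)[C@@](C)(O)[C@@H]4[C@H](OC(O[Sm](I)I)=CC)C3=O | intermediate
36 | tricyclic ring-fusion olefin: C2=C7; C5 dioxolane; 8α-OH; C17 β on C8 and lactonised to O9 (17-epi methyl); ring A complete | C1CC2(OCCO2)CC3=C1[C@@]4(C)[C@H]5O[C@H]5[C@@H](OC(=O)CCC)[C@@](C)(O)[C@@H]4[C@@H]6OC(=O)[C@@H](C)[C@]36O | intermediate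
37 | primary ozonide (1,2,3-trioxolane on C2–C7) | C1CC2(OCCO2)CC3(OOO6)C16[C@@]4(C)[C@H]5O[C@H]5[C@@H](OC(=O)CCC)[C@@](C)(O)[C@@H]4[C@@H]7OC(=O)[C@@H](C)[C@]37O | intermediate
38 | bridged 1,2,4-trioxolane spanning C2 and C7 | C12(OCCO1)CCC(OO6)(O7)[C@@]3(C)[C@H]4O[C@H]4[C@@H](OC(=O)CCC)[C@@](C)(O)[C@@H]3[C@@H]5OC(=O)[C@@H](C)[C@]5(O)C67C2 | intermediate
39 | ten-membered C2/C7 diketone (C5 dioxolane; O9 lactone; 8-OH) | C12(OCCO1)CCC(=O)[C@@]3(C)[C@H]4O[C@H]4[C@@H](OC(=O)CCC)[C@@](C)(O)[C@@H]3[C@@H]5OC(=O)[C@@H](C)[C@]5(O)C(=O)C2 | intermediate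
40 | 7-hydroxy C2 ketone (O9 lactone; C7 as in target) | C12(OCCO1)CCC(=O)[C@@]3(C)[C@H]4O[C@H]4[C@@H](OC(=O)CCC)[C@@](C)(O)[C@@H]3[C@@H]5OC(=O)[C@@H](C)[C@]5(O)[C@@H](O)C2 | intermediate
41 | 9-hydroxy O7 lactone, C17 epimer | C12(OCCO1)CCC(=O)[C@@]3(C)[C@H]4O[C@H]4[C@@H](OC(=O)CCC)[C@@](C)(O)[C@@H]3[C@H](O)[C@]5(O)[C@H](C)C(=O)O[C@H]5C2 | intermediate
42 | 9-hydroxy O7 lactone, natural C17 | C12(OCCO1)CCC(=O)[C@@]3(C)[C@H]4O[C@H]4[C@@H](OC(=O)CCC)[C@@](C)(O)[C@@H]3[C@H](O)[C@]5(O)[C@@H](C)C(=O)O[C@H]5C2 | intermediate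
43 | 9-acetate of 42 | C12(OCCO1)CCC(=O)[C@@]3(C)[C@H]4O[C@H]4[C@@H](OC(=O)CCC)[C@@](C)(O)[C@@H]3[C@H](OC(C)=O)[C@]5(O)[C@@H](C)C(=O)O[C@H]5C2 | intermediate
44 | C2=C3 trimethylsilyl enol ether, 8,11-bis(trimethylsilyl) ether | C12(OCCO1)CC=C(O[Si](C)(C)C)[C@@]3(C)[C@H]4O[C@H]4[C@@H](OC(=O)CCC)[C@@](C)(O[Si](C)(C)C)[C@@H]3[C@H](OC(C)=O)[C@]5(O[Si](C)(C)C)[C@@H](C)C(=O)O[C@H]5C2 | intermediate
45 | (Z)-C3=C4 C2 enone, 8,11-bis(trimethylsilyl) ether | C12(OCCO1)/C=C\C(=O)[C@@]3(C)[C@H]4O[C@H]4[C@@H](OC(=O)CCC)[C@@](C)(O[Si](C)(C)C)[C@@H]3[C@H](OC(C)=O)[C@]5(O[Si](C)(C)C)[C@@H](C)C(=O)O[C@H]5C2 | intermediate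
46 | C2 allylic alcohol (C2 as in target) | C12(OCCO1)/C=C\[C@H](O)[C@@]3(C)[C@H]4O[C@H]4[C@@H](OC(=O)CCC)[C@@](C)(O[Si](C)(C)C)[C@@H]3[C@H](OC(C)=O)[C@]5(O[Si](C)(C)C)[C@@H](C)C(=O)O[C@H]5C2 | intermediate
47 | 2,12-dibutanoate | C12(OCCO1)/C=C\[C@H](OC(=O)CCC)[C@@]3(C)[C@H]4O[C@H]4[C@@H](OC(=O)CCC)[C@@](C)(O[Si](C)(C)C)[C@@H]3[C@H](OC(C)=O)[C@]5(O[Si](C)(C)C)[C@@H](C)C(=O)O[C@H]5C2 | intermediate
48 | C5 enone 8,11-diol (target lacking Cl and with C5=O) | O=C1/C=C\[C@H](OC(=O)CCC)[C@@]2(C)[C@H]3O[C@H]3[C@@H](OC(=O)CCC)[C@@](C)(O)[C@@H]2[C@H](OC(C)=O)[C@]2(O)[C@@H](C)C(=O)O[C@H]2C1 | intermediate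
49 | C5=C6 trimethylsilyl dienol ether, 8,11-bis(trimethylsilyl) ether | C[Si](C)(C)OC1/C=C\[C@H](OC(=O)CCC)[C@@]2(C)[C@H]3O[C@H]3[C@@H](OC(=O)CCC)[C@@](C)(O[Si](C)(C)C)[C@@H]2[C@H](OC(C)=O)[C@]2(O[Si](C)(C)C)[C@@H](C)C(=O)O[C@H]2C=1 | intermediate
50 | 6-chloro C5 enone, 8,11-bis(trimethylsilyl) ether (C6 as in target) | O=C1/C=C\[C@H](OC(=O)CCC)[C@@]2(C)[C@H]3O[C@H]3[C@@H](OC(=O)CCC)[C@@](C)(O[Si](C)(C)C)[C@@H]2[C@H](OC(C)=O)[C@]2(O[Si](C)(C)C)[C@@H](C)C(=O)O[C@H]2[C@H]1Cl | intermediate
51 | 8,11-bis(trimethylsilyl) ether of the target | C=C1/C=C\[C@H](OC(=O)CCC)[C@@]2(C)[C@H]3O[C@H]3[C@@H](OC(=O)CCC)[C@@](C)(O[Si](C)(C)C)[C@@H]2[C@H](OC(C)=O)[C@]2(O[Si](C)(C)C)[C@@H](C)C(=O)O[C@H]2[C@H]1Cl | intermediate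
52 | CNP0188106.1 | C=C1/C=C\[C@H](OC(=O)CCC)[C@@]2(C)[C@H]3O[C@H]3[C@@H](OC(=O)CCC)[C@@](C)(O)[C@@H]2[C@H](OC(C)=O)[C@]2(O)[C@@H](C)C(=O)O[C@H]2[C@H]1Cl | target

**Count and risks**

Total: 32 steps. Longest linear sequence: 32 steps (1 → 52); 5, 6 and 33 are bought.

Step 31 (C6 chlorination). Chlorine may be delivered to the wrong face of the C5=C6 enol ether, or the chloro ketone may enolise and expel the C7 lactone oxygen. The fallback sets out from silyl dienol ether 49. DMDO followed by mild acidic work-up (Rubottom oxidation) should give the 6-hydroxy enone F1, whose oxygen sits on the face that a wrong chlorination would have used. MsCl/Et3N at −40 °C converts it into the α-keto mesylate F2, and LiCl in DMF displaces the mesylate with inversion (SN2 next to a carbonyl), which returns to the route at 50.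

Step 23 (ozonolysis). Over-oxidation or fragmentation next to the free allylic C8 hydroxyl, or transannular aldol closure of the diketone during work-up, may erode the product. The fallback sets out from 36. Stoichiometric OsO4 in pyridine with NaHSO3 work-up should give the C2,C7 cis-diol F3 (either face serves). Glycol cleavage with Pb(OAc)4 in benzene over K2CO3 at 0 °C then rejoins the route at 39 under neutral, non-peroxidic conditions.

Step 27 (C3=C4 enone). β-Hydride elimination from the palladium enolate may give the trans olefin or a mixture of geometries. The fallback sets out from silyl enol ether 44. PhSeCl at −78 °C gives the 3-phenylselanyl ketone F4, and H2O2/pyridine triggers selenoxide syn-elimination. Any (E)-enone F5 that forms is equilibrated to the less strained cis isomer with catalytic PhSSPh under visible light, which returns to the route at 45.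

Further compounds
F1 | step 31 | 6-hydroxy C5 enone 8,11-bis(trimethylsilyl) ether (C6 oxygen on the face opposite to the target chlorine) | O=C1/C=C\[C@H](OC(=O)CCC)[C@@]2(C)[C@H]3O[C@H]3[C@@H](OC(=O)CCC)[C@@](C)(O[Si](C)(C)C)[C@@H]2[C@H](OC(C)=O)[C@]2(O[Si](C)(C)C)[C@@H](C)C(=O)O[C@H]2[C@@H]1O
F2 | step 31 | 6-mesylate of F1 | O=C1/C=C\[C@H](OC(=O)CCC)[C@@]2(C)[C@H]3O[C@H]3[C@@H](OC(=O)CCC)[C@@](C)(O[Si](C)(C)C)[C@@H]2[C@H](OC(C)=O)[C@]2(O[Si](C)(C)C)[C@@H](C)C(=O)O[C@H]2[C@@H]1OS(C)(=O)=O
F3 | step 23 | C2,C7 cis-diol of 36 | C1CC2(OCCO2)CC3(O)C1(O)[C@@]4(C)[C@H]5O[C@H]5[C@@H](OC(=O)CCC)[C@@](C)(O)[C@@H]4[C@@H]6OC(=O)[C@@H](C)[C@]36O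
F4 | step 27 | 3-phenylselanyl C2 ketone 8,11-bis(trimethylsilyl) ether | C12(OCCO1)CC([Se]c6ccccc6)C(=O)[C@@]3(C)[C@H]4O[C@H]4[C@@H](OC(=O)CCC)[C@@](C)(O[Si](C)(C)C)[C@@H]3[C@H](OC(C)=O)[C@]5(O[Si](C)(C)C)[C@@H](C)C(=O)O[C@H]5C2
F5 | step 27 | (E)-C3=C4 isomer of 45 | C12(OCCO1)/C=C/C(=O)[C@@]3(C)[C@H]4O[C@H]4[C@@H](OC(=O)CCC)[C@@](C)(O[Si](C)(C)C)[C@@H]3[C@H](OC(C)=O)[C@]5(O[Si](C)(C)C)[C@@H](C)C(=O)O[C@H]5C2
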